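In a one-step world, starting material and reagent turn into product over the catalyst, one of each, as far as the smaller charge allows. Here the ochre run has not been read, and the other runs must tell us what it does.

in all of them: free catalyst 0.00130 M

| flask | starting material | reagent | time |
|---|---|---|---|
| red | 0.250 M | 0.375 M |  |
| violet | 0.150 M | 0.275 M |  |
| green | 0.380 M | 0.375 M |  |
| amber | 0.250 M | 0.560 M |  |
| ochre | 0.610 M | 0.375 M | 14 min |

- red run (time / min: [starting material] / M): 1.1: 0.2257; 3.2: 0.1937; 6.2: 0.1670; 9.8: 0.1493; 14: 0.1326
- violet run (time / min: [starting material] / M): 1.1: 0.1356; 3.2: 0.1177; 6.2: 0.0994; 9.8: 0.0893; 14: 0.0804
- green run (time / min: [starting material] / M): 1.1: 0.3384; 3.2: 0.2891; 6.2: 0.2456; 9.8: 0.2119; 14: 0.1863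
- amber run (time / min: [starting material] / M): 1.1: 0.2228; 3.2: 0.1903; 6.2: 0.1663; 9.8: 0.1466; 14: 0.1342

(each reading ± 8 × 10⁻⁴ M)

- how the opening rate goes with [starting material] round the charge of the red run: the exponent of the rate at two percent of starting material gone to product (one fixed amount of product, the same in the runs compared)
- how the opening rate goes with [reagent] round the charge of the red run: the exponent of the rate at two percent of starting material gone to product
- starting material in the ochre run at 14 min, as a share of the starting material charged

- Overall: starting material + reagent -> product, with free catalyst as catalyst.
- Constant volume, constant temperature.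
- A reading of a species includes what of it is bound.
- An order is taken over about fifteen percent of the charge, up and down.

The readings leave that one-step world. In the red run, starting material goes at 0.0221 M min⁻¹ over the first reading and at 0.00398 M min⁻¹ over the last stretch, a fall of 5.55 times. Its level has dropped by 1.77 times, and even the square of that, 3.13, is smaller, so we take the catalytic path to be stopping.

What remains late seems not to need reagent: over that stretch the amber run, with more reagent than the red run, loses less. We assume this late loss goes with the square of starting material, so the reciprocal of its level climbs in a straight line. We read the slope in the green run, whose final level is the highest, so that the scatter weighs least: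

tail slope = (1/0.1863 M − 1/0.2119 M) / 4.20 min = 0.154 L mol⁻¹ min⁻¹

Running that line back to the start gives a level below the charge. The gap in the green run reads 0.0681 M, and we carry it as the catalyst budget, the amount of starting material we take the catalyst to turn before it stops. With the same slope, the red run reads 0.0641 M, the amber run 0.0610 M and the violet run 0.0527 M. From the violet run to the green run these readings grow by a factor of 1.29, less than the factor of 2.53 in the starting material charge, so we take the green reading over to the ochre run as an estimate; it is smaller than the reagent charge there.

Our reckoning for the share left in the ochre run at 14 min builds up as follows: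

main step, reagent as limiting reagent: (0.610 M − 0.375 M) / 0.610 M = 38.5 %

catalyst held to its budget: (0.610 M − 0.0681 M) / 0.610 M = 88.8 %

tail added: 1 / (1/(0.610 M − 0.0681 M) + 0.154 L mol⁻¹ min⁻¹ × 14 min) = 0.250 M, a share of 40.9 %

The forecast gives 1.1 for the order in starting material, 0.15 for the order in reagent and 48 % left in the ochre run. Its reasoning opens with the remark that “The fraction of starting material left against time is nearly the same in all runs”. Our 40.9 % lies below its share.

The flask gives 0.61 for the order in starting material, 0.40 for the order in reagent and 40.0 % left in the ochre run, with these steps behind it:

    free catalyst + starting material → catalyst-substrate complex (91.20 L mol⁻¹ min⁻¹)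
    catalyst-substrate complex + reagent → product + free catalyst (93.00 L mol⁻¹ min⁻¹)
    free catalyst + starting material → spent catalyst + starting material (2.340 L mol⁻¹ min⁻¹)
    2 starting material → homo dimer (0.07980 L mol⁻¹ min⁻¹)

Of the 0.366 M of starting material gone in the ochre run, the catalyst budget of 0.0681 M, as read in the green run, is 18.6 %. In the violet run, the product made came to a quarter of the charge, 0.0375 M, at 7.23 min, which is 55.1 % of that budget.

Readings and results are calculated for an exercise, noise included.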